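The numbers in the tables come from a simulation with made-up constants; scatter was added.

**The ratio.** Monomer in chains gains while adding outruns the back step, so the number to watch is the ratio of those two steps. Its zero of scale is 1, where chains are made as fast as they are unmade. Adding goes with living ends and [free monomer]; the back step, taken here as first order, goes with living ends but not with [free monomer]. The ratio is then [free monomer] over a ceiling, the equilibrium monomer concentration, at which the two steps balance.

| setting | larch | maple | alder | summer | dusk |
|---|---|---|---|---|---|
| free monomer | 0.87 M | 2 M | 1.3 M | 1.3 M | 1.3 M |
| pre-initiator | 7.3 mM | 7.3 mM | 3.6 mM | 7.3 mM | 7.3 mM |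
| remark | run made earlier | run made earlier | run made earlier |  |  |
| time |  |  |  | 40 h | 20 h |

| run | time / h | monomer in chains / % | free monomer / % |
|---|---|---|---|
| larch | 2.50 | 0 | 95.7 |
| larch | 5.00 | 3.1 | 88.4 |
| larch | 10.0 | 11.1 | 74.6 |
| larch | 15.0 | 19.7 | 60.6 |
| larch | 30.0 | 38.8 | 34.2 |
| maple | 6.00 | 5.2 | 86.3 |
| maple | 12.0 | 18.5 | 67.6 |
| maple | 20.0 | 34.2 | 42.0 |
| maple | 25.0 | 45.3 | 31.0 |
| maple | 30.0 | 49.9 | 22.6 |
| alder | 3.00 | 0.4 | 95.2 |
| alder | 8.00 | 4.6 | 83.2 |
| alder | 15.0 | 10.4 | 68.0 |
| alder | 25.0 | 23.8 | 47.6 |
| alder | 30.0 | 27.2 | 38.1 |

(standard deviation of a reading: 1 percentage point)

* which of the two ends with the longer chains by the average number of monomer units in a chain (chains begun, living or dead) ("neither" if they lie within 10%) (summer / dusk / neither)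
* average number of monomer units in a chain (chains begun, living or dead) at the end, summer
* average number of monomer units in a chain (chains begun, living or dead) at the end, dusk

- the average divides the monomer in chains by the number of chains begun, living and dead together
- what may be going on: free monomer + living end -> monomer in chains + living end; free monomer + initiator -> living end + monomer in chains; monomer in chains + living end -> free monomer + living end; pre-initiator <-> initiator; free monomer -> uncatalysed product
- the earlier runs do not show the number of chains; that part of a forecast is a guess

**Reading it.** Larch and maple hold equal pre-initiator, so this reckoning takes their living ends as alike at equal times. Their gains then stand as their excesses of [free monomer] over the ceiling. From 20.0 h to 30.0 h, maple gains 0.314 M at a mean [free monomer] of 0.646 M. Larch, read between its readings, gains 0.111 M at 0.374 M. Solving gives a ceiling of 0.226 M, a reading that carries the scatter.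

**The decision.** Should the flask stand 40 h or stop at 20 h? Placing it between larch and maple by charge gives [free monomer] of 0.625 M at 20 h and 0.387 M at 30.0 h. The same fall repeated gives 0.240 M at 40 h. The ratio thus sinks from 2.77 to 1.06, close to balance. The count of chains is a guess, but it should still climb while monomer in chains stalls, so this reckoning commits to neither and stops at 20 h.

**The result.** The forecast gave 103 for summer and 67 for dusk, hence summer, and reported “depolymerisation not clearly visible”. The flask gives 121 units in summer and 116 in dusk, so neither.

    free monomer + living end → monomer in chains + living end, rate k1*[living end]*[free monomer] (k = 16.0 /M/h)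
    free monomer + initiator → living end + monomer in chains (k = 4.20 /M/h)
    monomer in chains + living end → free monomer + living end, rate k3*[living end] as long as [monomer in chains] is above zero (k = 3.20 /h)
    pre-initiator ⇌ initiator (K = 1.90, k = 0.0360 /h)
    free monomer → uncatalysed product (k = 0.0150 /h)

**Near balance.** Summer's free monomer at 40.0 h is 0.236 M, which stands above the ceiling of 0.226 M read from the runs. Monomer in chains in summer is made 1.19 times faster than used up at that time, against 2.98 times at 19.8 h, while living end rises from 0.00368 M to 0.00549 M. The neighbour of summer charged with 0.52 M ends at 0.187 M of free monomer, which is less than that ceiling as read, and its chains average 26.4 units.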